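**Remark on the chemistry.** Which antipode of BINAP leads to the (R)-enone 6 cannot be derived from the substrate; whichever delivers it is to be used, and the choice is checked by the first chiral analysis of 6.

Side-chain carbons are numbered C1' (benzylic) to C15'.

## Analysis of the target

Target 29 is a toluhydroquinone monomethyl ether (5-hydroxy-2-methoxy-3-methylphenyl) carrying a rearranged C15 terpenoid chain, whose only ring is the cyclopentane C7'–C11'. C7' and C11' are adjacent quaternary stereocentres, both R, each with a methyl group. The two methyls are cis, so the two arms (C6' on C7', C12' on C11') are cis as well. The only other stereo-element is the E-configured trisubstituted alkene C2'=C3'.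

Both ketones (C5' and C12') are β,γ-unsaturated and will slip into conjugation with acid or base. They also stand in a 1,5-relationship, so an enolate of either can close a six-membered aldol ring. The para-methoxyphenol is electron-rich and is easily oxidised to a quinone.

The difficulty is twofold: two contiguous quaternary carbons must be made on a five-membered ring as one enantiomer with no other stereocentre to lean on, and two isomerisation-prone skipped enones must be carried through the endgame.

The plan rests on reading the cyclopentane C7'–C11' together with C6', C5' and C12' as a bicyclo[3.3.0]octenone in which the bond C5'–C12' is surplus. C7' with its methyl is then the inner carbon of a 1,1-disubstituted alkene, C11' and C12' are the carbons of a tethered alkyne, and C5' is carbon monoxide.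

## Retrosynthetic reasoning

**Endgame, 29 ⇒ 28 ⇒ 27.** No C–C bond is cut. The phenol is released last from silyl ether 28, because a free para-methoxyphenol would not survive the oxidation before it. The C12' ketone of 28 is traced back to the carbinol in 27, so that this ketone appears only after the last carbanion chemistry is over.

**C4'–C5', 27 ⇒ 26 ⇒ 24 + 14.** This cut divides the molecule into an achiral aryl–allyl half and the chiral cyclopentane half, of similar size. C4' is allylic, so a sulfonyl group there gives a stabilised nucleophile (25, from 24) that keeps the E geometry and reacts at its α-carbon. C5' is at the acid oxidation level and is tied up with the C12' oxygen as δ-lactone 14, which serves both as acyl donor and as protection of the carbinol. The forward sequence must acylate, then remove the sulfonyl group reductively so that the dienolate is protonated at C4'.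

**C13'–C14' and C12'–C13', 14 ⇒ 13 ⇒ 11 + 12, and 11 ⇒ 10.** A prenyl metal would add to aldehyde 10 through its γ-carbon and give the branched carbinol. C13' is therefore introduced as an epoxide methylene and C14'–C15' as the alkenyl Grignard reagent 12, which can only give the linear chain. The opening has to occur at the epoxide CH2 without attack on the ester.

**C5'–C12' (ring cleavage), 10 ⇒ 9 ⇒ 7.** The two arms are the two ends of one double bond. Because that double bond is an enol ether, oxidative cleavage gives an aldehyde at C12' and an acid at C5', differentiated without any extra step.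

**C11'–CH3, 7 ⇒ 6.** C11' is the β-carbon of enone 6, so the methyl is added in a conjugate sense. Only the cis-fused diquinane can form, which fixes C11' relative to C7'. The enolate must be captured as the enol ether towards C12'; the corresponding ketone would be meso, so the position of this double bond is the only place where the chirality is stored at that stage.

**Key disconnection, 6 ⇒ 4 + 5.** Three bonds (C7'–C11', C6'–C5', C5'–C12') and both rings go back to enyne 4 and carbon monoxide 5. The quaternary centre C7' is created in the same event that closes the carbocycle.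

**Enyne, 4 ⇒ 2 + 3, 2 ⇒ 1.** The C7'–C8' bond is cut so that the alkene comes from Grignard reagent 3 and the alkyne with its tether from alcohol 1.

**Aryl–allyl sulfone, 24 ⇒ 22 ⇒ 19 + 20, and 19 ⇒ 18 ⇒ 16 ⇒ 15.** The aryl–C1' bond is cut in an SN2' sense, so that vinyl oxirane 20 supplies C1'–C4' with the E alkene and an oxygen handle for the sulfonyl group. The arene 19 is reached from bromophenol 15, whose bromine and methyl already flank the oxygen that becomes the methoxy group; the para oxygen is introduced at the only unhindered C–H.

## Alternatives that were turned down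

**Alternative 1: double methylation of a fused menthyloxybutenolide.**
- Disconnection: the two C–CH3 bonds at C7' and C11'. The ring is preformed as the cyclopentene-fused menthyloxybutenolide A1, with C6' as acetal carbon and C12' as lactone carbonyl.
- Forward key step: a methylcuprate adds to C7' of A1 anti to the menthyloxy group, and the lactone enolate is C-methylated at C11', giving the cis-dimethyl lactone acetal A2 in one flask.
- For: the stereochemical information is a stoichiometric acetal auxiliary, so diastereomers can be separated and the absolute configuration secured without an enantioselective catalyst. On this point it is stronger than the chosen route. The two arms also arrive differentiated.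
- Against: the β-carbon of A1 belongs to a tetrasubstituted alkene, the least reactive class of butenolide for cuprate addition, and the alkylation must then build a second quaternary carbon beside the first. C6' arrives as an acetal carbon directly on C7', whereas the target has a methylene there and the carbonyl one carbon further out, so C6' must be deoxygenated and the chain extended by one carbon. C12' arrives as a carboxyl carbon that must become a ketone bearing a linear prenyl group at a neopentyl position. A1 itself has to be made and its acetal epimers separated.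
- Comparison: the chosen route delivers C6' as CH2 and C5' as carbonyl directly, needs no auxiliary, and reaches the differentiated aldehyde and acid three steps after ring formation. In exchange it depends on a catalyst-controlled enantiomeric purity that cannot be upgraded through a crystalline diastereomer.

**Alternative 2: De Mayo photocycloaddition.**
- Disconnection: C11'–C12' and C7'–C6'. The ring is the symmetrical alkene A4 (1,2-dimethylcyclopentene) and four chain carbons come from the chiral dioxinone A3 (enantiomer giving the drawn photoadduct).
- Forward key step: irradiation near 300 nm joins A3 and A4 to the cyclobutane photoadduct A5. Opening the dioxanone and retro-aldol cleavage would leave an acetic acid arm on C7' and an acetyl group on C11'.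
- For: both quaternary carbons already exist in a cheap alkene, no nucleophile has to create a quaternary centre, the cis relationship is enforced by the cyclobutane, and C5' and C12' arrive at useful oxidation levels in one step. In bond economy at the quaternary carbons it is at least equal to the chosen route, and it is shorter to the ring.
- Against: because A4 is symmetrical, the enantiomer obtained after fragmentation depends on two independent selectivities, the face of A3 attacked and the orientation of the carbocycle relative to the dioxanone (cis-anti-cis versus cis-syn-cis). These lead to opposite enantiomers, so both must be high. A tetrasubstituted alkene is a slow partner for an excited enone and hydrogen abstraction competes. C13' arrives as an acetyl methyl, and joining C14'=C15' to it needs alkenylation of an enolate carbon (a base-sensitive skipped enone formed early) or an aldol condensation (the conjugated isomer). C5' must still be joined to C4' as in the chosen route.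
- Comparison: the chosen route has a single enantio-determining event, the second centre follows from ring strain, and C13'–C15' is built by an epoxide opening that cannot misplace the double bond.

**Alternative 3: Weiss–Cook diquinane.**
- Disconnection: C7'–C8', C11'–C10', C7'–C6' and C11'–C12'. Both rings are assembled around the two methyl-bearing carbons of biacetyl A6 with two molecules of dimethyl 3-oxoglutarate A7.
- Forward key step: condensation in buffered water, then acid hydrolysis and decarboxylation in the same flask, giving the meso dione A8.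
- For: commodity materials, no metal, four C–C bonds, both quaternary carbons, and cis geometry guaranteed by ring fusion. As a construction of the skeleton it is more robust and cheaper than the chosen key step.
- Against: A8 is meso and carries one carbonyl too many. The ketone at C9' must be removed, which first needs two equivalent ketones to be told apart, then a deoxygenation, to reach the meso monoketone A9. Chirality can only then be introduced, by enantiotopic deprotonation with a stoichiometric chiral lithium amide and silylation, which leads to enol ether 7 of the present route.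
- Comparison: about five steps to 7 against four, with a redox detour at C9' and the enantiomeric purity resting on a stoichiometric chiral base. The chosen route introduces no atom that must be removed and sets the configuration catalytically as the ring forms. The meso nature of A9 is nevertheless used below as a reserve.

Key step: step 3

## Route

**Step 1**
Reactants: 1 pent-4-yn-1-ol
Product: 2 pent-4-yn-1-yl 4-methylbenzenesulfonate
Conditions: TsCl, Et3N, DMAP (cat.), CH2Cl2, 0 °C → rt
Reagents that add atoms: 4-methylbenzenesulfonyl chloride, Cc1ccc(cc1)S(Cl)(=O)=O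
Why: Sulfonylation of a primary alcohol; the terminal alkyne is inert and the tosylate is the leaving group for the coupling that follows.

**Step 2**
Reactants: 2 pent-4-yn-1-yl 4-methylbenzenesulfonate; 3 isopropenylmagnesium bromide
Product: 4 6-methylhept-6-en-1-yne
Conditions: 3 (2.5 equiv), Li2CuCl4 (3 mol%), THF, −20 °C → rt; aq. NH4Cl
Reagents that add atoms: none
Why: Copper-catalysed sp2–sp3 cross-coupling of an alkenyl Grignard reagent with a primary tosylate. The first equivalent of 3 deprotonates the alkyne, whose magnesium acetylide does not couple and is re-protonated on work-up, which is why an excess is used.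

**Step 3**
Reactants: 4 6-methylhept-6-en-1-yne; 5 carbon monoxide
Product: 6 (R)-5-methylbicyclo[3.3.0]oct-1-en-3-one
Conditions: [Rh(CO)2Cl]2 (3 mol%), BINAP (9 mol%, antipode chosen for (R)-6), AgOTf (12 mol%), CO (1 atm), THF, 90 °C, slow addition of 4
Reagents that add atoms: none
Why: Alkyne and alkene of 4 bind to the cationic monovalent rhodium–BINAP fragment (chloride removed by AgOTf), oxidative cyclisation gives a rhodacyclopentene, CO inserts into a Rh–C bond and reductive elimination releases 6; the closest known reaction type is the catalytic asymmetric intramolecular Pauson–Khand-type (2+2+1) cyclocarbonylation of 1,6-enynes. The cyclopentane C7'–C11' closes in the oxidative cyclisation through bond C7'–C11', a five-membered ring formed exo with respect to both π bonds across the three-carbon tether. The cyclopentenone closes in the carbonylation, CO becoming C5' bonded to C6' and C12', as the second ring of the fused bicycle. The only new stereocentre, quaternary C7', is set in the oxidative cyclisation, where the C2-symmetric diphosphine decides which enantiotopic face of the 1,1-disubstituted alkene bonds to C11'; it cannot epimerise afterwards. Regiochemistry needs no control because the tether allows one mode of coupling. The selectivities required are enantioface selection and chemoselectivity for cyclocarbonylation over alkyne oligomerisation and cycloisomerisation to a 1,4-diene; the CO atmosphere and slow addition at high dilution are meant to secure the latter. Terminal alkynes and 1,1-disubstituted alkenes are each known in this reaction, but their combination in a tether without geminal substituents is the least favourable case, so the risk of the route is concentrated here.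

**Step 4**
Reactants: 6 (R)-5-methylbicyclo[3.3.0]oct-1-en-3-one
Product: 7 (1S,5R)-1,5-dimethyl-3-(trimethylsilyloxy)bicyclo[3.3.0]oct-2-ene
Conditions: MeMgBr, CuBr·SMe2 (20 mol%), Me3SiCl, HMPA, THF, −78 → −40 °C; Et3N, pentane, cold aq. NaHCO3; used crude
Reagents that add atoms: methylmagnesium bromide, C[Mg]Br; chlorotrimethylsilane, C[Si](C)(C)Cl
Why: Copper-catalysed conjugate addition accelerated by the chlorosilane, which also traps the enolate as the enol ether towards C12'. The methyl can reach C11' only on the face that gives the cis-fused diquinane, so it comes out cis to the C7' methyl. The derived ketone would be meso, so 7 must be carried on without hydrolysis.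

**Step 5**
Reactants: 7 (1S,5R)-1,5-dimethyl-3-(trimethylsilyloxy)bicyclo[3.3.0]oct-2-ene
Product: 9 2-[(1R,2R)-2-formyl-1,2-dimethylcyclopentyl]acetic acid, via trimethylsilyl ester 8 (not isolated)
Conditions: O3, CH2Cl2, −78 °C; Me2S, −78 °C → rt; H2O
Reagents that add atoms: ozone, [O-][O+]=O
Why: Ozonolysis of a silyl enol ether cleaves C5'=C12' into an aldehyde (C12') and a silyl ester (C5') that hydrolyses to the acid on work-up. Both stereocentres are quaternary and are not touched.

**Step 6**
Reactants: 9 2-[(1R,2R)-2-formyl-1,2-dimethylcyclopentyl]acetic acid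
Product: 10 methyl 2-[(1R,2R)-2-formyl-1,2-dimethylcyclopentyl]acetate
Conditions: MeI, K2CO3, DMF, rt
Reagents that add atoms: iodomethane, CI
Why: SN2 O-alkylation of the carboxylate, which also draws any cyclic pseudo-acid form into the open ester. The aldehyde has no α-hydrogen and tolerates the base.

**Step 7**
Reactants: 10 methyl 2-[(1R,2R)-2-formyl-1,2-dimethylcyclopentyl]acetate
Product: 11 methyl 2-[(1R,2R)-1,2-dimethyl-2-(oxiran-2-yl)cyclopentyl]acetate
Conditions: Me3S+ I−, n-BuLi, THF, −10 °C; then 10, −10 °C → rt
Reagents that add atoms: trimethylsulfonium iodide, C[S+](C)C.[I-]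
Why: Corey–Chaykovsky epoxidation; the sulfur ylide adds to the aldehyde far faster than to the hindered ester and delivers C13' as the epoxide methylene. The new centre at C12' is not controlled and need not be, since it becomes a carbonyl carbon in step 16.

**Step 8**
Reactants: 11 methyl 2-[(1R,2R)-1,2-dimethyl-2-(oxiran-2-yl)cyclopentyl]acetate; 12 2-methylprop-1-en-1-ylmagnesium bromide
Product: 14 (4aR,7aR)-4a,7a-dimethyl-1-(3-methylbut-2-en-1-yl)hexahydrocyclopenta[c]pyran-3(1H)-one, via hydroxy ester 13 (not isolated)
Conditions: 12 (1.3 equiv), CuI (15 mol%), THF, −40 → 0 °C; aq. NH4Cl; PPTS (cat.), PhMe, 60 °C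
Reagents that add atoms: none
Why: Copper-catalysed SN2 opening of the epoxide at its CH2 terminus by the alkenyl Grignard reagent gives the linear C12'–C13'–C14'=C15' pattern. The cis hydroxy ester then closes to the six-membered lactone, helped by the two quaternary carbons (Thorpe–Ingold effect). 14 is a mixture of C12' epimers.

**Step 9**
Reactants: 15 2-bromo-6-methylphenol
Product: 16 1-bromo-2-methoxy-3-methylbenzene
Conditions: MeI, K2CO3, acetone, reflux
Reagents that add atoms: iodomethane, CI
Why: Williamson ether synthesis on a phenoxide; the hindered oxygen is methylated first, so the later para oxygen can carry a different group.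

**Step 10**
Reactants: 16 1-bromo-2-methoxy-3-methylbenzene
Product: 18 3-bromo-4-methoxy-5-methylphenol, via pinacol arylboronate 17 (not isolated)
Conditions: B2pin2, [Ir(OMe)(cod)]2 (1.5 mol%), 4,4'-di-tert-butyl-2,2'-bipyridine (3 mol%), THF, 80 °C; then KHSO5 (Oxone), acetone/H2O, rt
Reagents that add atoms: bis(pinacolato)diboron, CC1(C)OB(OC1(C)C)B1OC(C)(C)C(C)(C)O1 (boron in 17 only); potassium peroxymonosulfate, [K+].OOS(=O)(=O)[O-] (phenol oxygen)
Why: Iridium-catalysed C–H borylation is governed by sterics and takes the only C–H without an ortho substituent, para to the methoxy group. Oxidation of the C–B bond then gives the phenol; the aryl bromide is tolerated.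

**Step 11**
Reactants: 18 3-bromo-4-methoxy-5-methylphenol
Product: 19 (3-bromo-4-methoxy-5-methylphenoxy)tri(propan-2-yl)silane
Conditions: i-Pr3SiCl, imidazole, DMF, rt
Reagents that add atoms: chlorotri(propan-2-yl)silane, CC(C)[Si](Cl)(C(C)C)C(C)C
Why: Silylation of the phenol; the bulky aryl silyl ether withstands the organometallic steps and the oxidation, and leaves under buffered fluoride at the end.

**Step 12**
Reactants: 19 (3-bromo-4-methoxy-5-methylphenoxy)tri(propan-2-yl)silane; 20 2-ethenyl-2-methyloxirane
Product: 22 (2E)-4-{2-methoxy-3-methyl-5-[tri(propan-2-yl)silyloxy]phenyl}-2-methylbut-2-en-1-ol, via arylmagnesium bromide 21 (not isolated)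
Conditions: Mg, THF, 50 °C; then CuI (10 mol%), 20, THF, −30 → 0 °C
Reagents that add atoms: magnesium, [Mg] (in 21 only)
Why: Grignard formation followed by copper-catalysed SN2' opening of the vinyl oxirane, which forms the aryl–C1' bond and moves the double bond to C2'=C3'. Reaction through the s-trans conformer of 20 should favour the E alkene; any Z isomer is removed here or at sulfone 24.

**Step 13**
Reactants: 22 (2E)-4-{2-methoxy-3-methyl-5-[tri(propan-2-yl)silyloxy]phenyl}-2-methylbut-2-en-1-ol
Product: 24 {3-[(2E)-4-(benzenesulfonyl)-3-methylbut-2-en-1-yl]-4-methoxy-5-methylphenoxy}tri(propan-2-yl)silane, via allylic bromide 23 (not isolated)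
Conditions: CBr4, PPh3, CH2Cl2, 0 °C; evaporate; PhSO2Na, DMF, rt
Reagents that add atoms: carbon tetrabromide, BrC(Br)(Br)Br (bromine in 23 only); sodium benzenesulfinate, [Na+].[O-]S(=O)c1ccccc1
Why: Appel bromination of the primary allylic alcohol and SN2 S-alkylation of the sulfinate at the primary carbon, both without allylic transposition. Aryl allyl sulfones tend to crystallise, which should help to secure geometric purity.

**Step 14**
Reactants: 24 {3-[(2E)-4-(benzenesulfonyl)-3-methylbut-2-en-1-yl]-4-methoxy-5-methylphenoxy}tri(propan-2-yl)silane; 14 (4aR,7aR)-4a,7a-dimethyl-1-(3-methylbut-2-en-1-yl)hexahydrocyclopenta[c]pyran-3(1H)-one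
Product: 26 (4E)-3-(benzenesulfonyl)-1-[(1R,2R)-2-(1-hydroxy-4-methylpent-3-en-1-yl)-1,2-dimethylcyclopentyl]-6-{2-methoxy-3-methyl-5-[tri(propan-2-yl)silyloxy]phenyl}-4-methylhex-4-en-2-one, via lithiated sulfone 25 (not isolated)
Conditions: 24 (2.2 equiv), n-BuLi (2.1 equiv), THF, −78 °C; then 14, −78 → −30 °C; aq. NH4Cl; excess 24 recovered
Reagents that add atoms: n-butyllithium, [Li]CCCC (lithium in 25 only)
Why: Claisen-type acylation of an α-sulfonyl allyl carbanion by a lactone forms C4'–C5'. The anion reacts at its α-carbon and keeps the E geometry, ring opening releases the C12' alkoxide, and the second equivalent of 25 deprotonates the acidic β-keto sulfone so that it is not attacked again. 26 is a mixture at C4' and C12', both of which are cleared later.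

**Step 15**
Reactants: 26 (4E)-3-(benzenesulfonyl)-1-[(1R,2R)-2-(1-hydroxy-4-methylpent-3-en-1-yl)-1,2-dimethylcyclopentyl]-6-{2-methoxy-3-methyl-5-[tri(propan-2-yl)silyloxy]phenyl}-4-methylhex-4-en-2-one
Product: 27 (4E)-1-[(1R,2R)-2-(1-hydroxy-4-methylpent-3-en-1-yl)-1,2-dimethylcyclopentyl]-6-{2-methoxy-3-methyl-5-[tri(propan-2-yl)silyloxy]phenyl}-4-methylhex-4-en-2-one
Conditions: SmI2 (3 equiv), THF/MeOH, −78 °C
Reagents that add atoms: none
Why: Reductive desulfonylation of a β-keto sulfone by electron transfer from divalent samarium. The samarium dienolate is protonated by methanol at C4' under kinetic control at low temperature, which leaves the alkene at C2'=C3'; an unactivated ketone and the aryl silyl ether are not reduced under these conditions.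

**Step 16**
Reactants: 27 (4E)-1-[(1R,2R)-2-(1-hydroxy-4-methylpent-3-en-1-yl)-1,2-dimethylcyclopentyl]-6-{2-methoxy-3-methyl-5-[tri(propan-2-yl)silyloxy]phenyl}-4-methylhex-4-en-2-one
Product: 28 1-[(1R,2R)-2-[(4E)-6-{2-methoxy-3-methyl-5-[tri(propan-2-yl)silyloxy]phenyl}-4-methyl-2-oxohex-4-en-1-yl]-1,2-dimethylcyclopentyl]-4-methylpent-3-en-1-one
Conditions: Dess–Martin periodinane, NaHCO3, CH2Cl2, 0 °C → rt
Reagents that add atoms: none
Why: Buffered hypervalent-iodine oxidation of the secondary carbinol to the ketone without acid or base strong enough to conjugate either skipped enone. Any cyclic hemiketal form of 27 is drained through the open hydroxy ketone. The silyl ether keeps the electron-rich phenol from being oxidised to a quinone.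

**Step 17**
Reactants: 28 1-[(1R,2R)-2-[(4E)-6-{2-methoxy-3-methyl-5-[tri(propan-2-yl)silyloxy]phenyl}-4-methyl-2-oxohex-4-en-1-yl]-1,2-dimethylcyclopentyl]-4-methylpent-3-en-1-one
Product: 29 1-[(1R,2R)-2-[(4E)-6-(5-hydroxy-2-methoxy-3-methylphenyl)-4-methyl-2-oxohex-4-en-1-yl]-1,2-dimethylcyclopentyl]-4-methylpent-3-en-1-one
Conditions: Bu4NF, AcOH (1:1), THF, 0 °C
Reagents that add atoms: none
Why: Fluoride cleaves the aryl silyl ether; acetic acid protonates the phenoxide at once, so the medium stays too weakly basic to enolise the β,γ-unsaturated ketones.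

## Compound list

1 | pent-4-yn-1-ol | C#CCCCO | starting material
2 | pent-4-yn-1-yl 4-methylbenzenesulfonate | C#CCCCOS(=O)(=O)c1ccc(C)cc1 | intermediate
3 | isopropenylmagnesium bromide | CC(=C)[Mg]Br | starting material
4 | 6-methylhept-6-en-1-yne | C#CCCCC(C)=C | intermediate
5 | carbon monoxide | [C-]#[O+] | starting material
6 | (R)-5-methylbicyclo[3.3.0]oct-1-en-3-one | O=C1C[C@@]2(C)CCCC2=C1 | intermediate
7 | (1S,5R)-1,5-dimethyl-3-(trimethylsilyloxy)bicyclo[3.3.0]oct-2-ene | C[Si](C)(C)OC1=C[C@]2(C)CCC[C@]2(C)C1 | intermediate
8 | trimethylsilyl 2-[(1R,2R)-2-formyl-1,2-dimethylcyclopentyl]acetate (formed in the flask) | C[Si](C)(C)OC(=O)C[C@@]1(C)CCC[C@@]1(C)C=O | intermediate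
9 | 2-[(1R,2R)-2-formyl-1,2-dimethylcyclopentyl]acetic acid | OC(=O)C[C@@]1(C)CCC[C@@]1(C)C=O | intermediate
10 | methyl 2-[(1R,2R)-2-formyl-1,2-dimethylcyclopentyl]acetate | COC(=O)C[C@@]1(C)CCC[C@@]1(C)C=O | intermediate
11 | methyl 2-[(1R,2R)-1,2-dimethyl-2-(oxiran-2-yl)cyclopentyl]acetate (both oxirane epimers) | COC(=O)C[C@@]1(C)CCC[C@@]1(C)C2CO2 | intermediate
12 | 2-methylprop-1-en-1-ylmagnesium bromide | CC(C)=C[Mg]Br | starting material
13 | methyl 2-[(1R,2R)-2-(1-hydroxy-4-methylpent-3-en-1-yl)-1,2-dimethylcyclopentyl]acetate (formed in the flask, both carbinol epimers) | COC(=O)C[C@@]1(C)CCC[C@@]1(C)C(O)CC=C(C)C | intermediate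
14 | (4aR,7aR)-4a,7a-dimethyl-1-(3-methylbut-2-en-1-yl)hexahydrocyclopenta[c]pyran-3(1H)-one (both C1 epimers) | O=C1C[C@@]2(C)CCC[C@@]2(C)C(CC=C(C)C)O1 | intermediate
15 | 2-bromo-6-methylphenol | Cc1cccc(Br)c1O | starting material
16 | 1-bromo-2-methoxy-3-methylbenzene | COc1c(C)cccc1Br | intermediate
17 | 2-(3-bromo-4-methoxy-5-methylphenyl)-4,4,5,5-tetramethyl-1,3,2-dioxaborolane (formed in the flask) | COc1c(C)cc(cc1Br)B2OC(C)(C)C(C)(C)O2 | intermediate
18 | 3-bromo-4-methoxy-5-methylphenol | COc1c(C)cc(O)cc1Br | intermediate
19 | (3-bromo-4-methoxy-5-methylphenoxy)tri(propan-2-yl)silane | COc1c(C)cc(O[Si](C(C)C)(C(C)C)C(C)C)cc1Br | intermediate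
20 | 2-ethenyl-2-methyloxirane (2-methyl-2-vinyloxirane) | CC1(C=C)CO1 | starting material
21 | {2-methoxy-3-methyl-5-[tri(propan-2-yl)silyloxy]phenyl}magnesium bromide (formed in the flask) | COc1c(C)cc(O[Si](C(C)C)(C(C)C)C(C)C)cc1[Mg]Br | intermediate
22 | (2E)-4-{2-methoxy-3-methyl-5-[tri(propan-2-yl)silyloxy]phenyl}-2-methylbut-2-en-1-ol | COc1c(C)cc(O[Si](C(C)C)(C(C)C)C(C)C)cc1C/C=C(\C)CO | intermediate
23 | {3-[(2E)-4-bromo-3-methylbut-2-en-1-yl]-4-methoxy-5-methylphenoxy}tri(propan-2-yl)silane (formed in the flask) | COc1c(C)cc(O[Si](C(C)C)(C(C)C)C(C)C)cc1C/C=C(\C)CBr | intermediate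
24 | {3-[(2E)-4-(benzenesulfonyl)-3-methylbut-2-en-1-yl]-4-methoxy-5-methylphenoxy}tri(propan-2-yl)silane | COc1c(C)cc(O[Si](C(C)C)(C(C)C)C(C)C)cc1C/C=C(\C)CS(=O)(=O)c2ccccc2 | intermediate
25 | α-lithio derivative of 24, lithium on the carbon bearing the sulfonyl group (formed in the flask) | COc1c(C)cc(O[Si](C(C)C)(C(C)C)C(C)C)cc1C/C=C(\C)C([Li])S(=O)(=O)c2ccccc2 | intermediate
26 | (4E)-3-(benzenesulfonyl)-1-[(1R,2R)-2-(1-hydroxy-4-methylpent-3-en-1-yl)-1,2-dimethylcyclopentyl]-6-{2-methoxy-3-methyl-5-[tri(propan-2-yl)silyloxy]phenyl}-4-methylhex-4-en-2-one (mixture at C3 and at the carbinol carbon) | COc1c(C)cc(O[Si](C(C)C)(C(C)C)C(C)C)cc1C/C=C(\C)C(S(=O)(=O)c2ccccc2)C(=O)C[C@@]1(C)CCC[C@@]1(C)C(O)CC=C(C)C | intermediate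
27 | (4E)-1-[(1R,2R)-2-(1-hydroxy-4-methylpent-3-en-1-yl)-1,2-dimethylcyclopentyl]-6-{2-methoxy-3-methyl-5-[tri(propan-2-yl)silyloxy]phenyl}-4-methylhex-4-en-2-one (both carbinol epimers) | COc1c(C)cc(O[Si](C(C)C)(C(C)C)C(C)C)cc1C/C=C(\C)CC(=O)C[C@@]1(C)CCC[C@@]1(C)C(O)CC=C(C)C | intermediate
28 | 1-[(1R,2R)-2-[(4E)-6-{2-methoxy-3-methyl-5-[tri(propan-2-yl)silyloxy]phenyl}-4-methyl-2-oxohex-4-en-1-yl]-1,2-dimethylcyclopentyl]-4-methylpent-3-en-1-one | COc1c(C)cc(O[Si](C(C)C)(C(C)C)C(C)C)cc1C/C=C(\C)CC(=O)C[C@@]1(C)CCC[C@@]1(C)C(=O)CC=C(C)C | intermediate
29 | 1-[(1R,2R)-2-[(4E)-6-(5-hydroxy-2-methoxy-3-methylphenyl)-4-methyl-2-oxohex-4-en-1-yl]-1,2-dimethylcyclopentyl]-4-methylpent-3-en-1-one | COc1c(C)cc(O)cc1C/C=C(\C)CC(=O)C[C@@]1(C)CCC[C@@]1(C)C(=O)CC=C(C)C | target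

## Step count and the least certain steps

Total: 17 steps. Longest linear sequence: 12 steps (steps 1–8, then 14–17); the aryl branch (steps 9–13) joins at step 14.

**Step 3 (key step).** Oligomerisation of the terminal alkyne and cycloisomerisation may outrun carbonylative cyclisation, because the tether has no substituents to favour ring closure. Enantioface discrimination at a 1,1-disubstituted alkene may also be insufficient.
Fallback, from 4 back to 7: the chirality is moved from the cyclisation to a later deprotonation, using the fact that the cis-dimethyl ketone is meso. Enyne 4 is cyclised with stoichiometric Co2(CO)8 and N-methylmorpholine N-oxide in CH2Cl2, a reaction that favours terminal alkynes, to give racemic 5-methylbicyclo[3.3.0]oct-1-en-3-one F1. The conjugate methylation of step 4 then gives the racemic silyl enol ether F2, which is hydrolysed on purpose with dilute HCl to cis-1,5-dimethylbicyclo[3.3.0]octan-3-one F3; both enantiomers of F1 converge on it. Enantiotopic deprotonation of F3 with one antipode of lithium bis(1-phenylethyl)amide (chosen in a test run) in THF at −100 °C with Me3SiCl present returns enol ether 7.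

**Step 4.** Addition to a fully substituted β-carbon beside a quaternary centre may be slow enough for γ-deprotonation of the enone or 1,2-addition to take over. Partial hydrolysis of the enol ether during isolation would erode the enantiomeric purity.
Fallback, from 6 back to 7: the methyl is built from a cyclopropane. Luche reduction (NaBH4, CeCl3, MeOH) gives (5R)-5-methylbicyclo[3.3.0]oct-1-en-3-ol F4. Simmons–Smith cyclopropanation (Et2Zn, CH2I2, CH2Cl2), which for reasons of ring strain can only occur on the face of the angular methyl, gives 6-methyltricyclo[4.3.0.0^1,3]nonan-4-ol F5. Dess–Martin oxidation gives 6-methyltricyclo[4.3.0.0^1,3]nonan-4-one F6. Lithium in liquid NH3/THF cleaves the exocyclic cyclopropane bond that overlaps with the carbonyl, which creates the C11' methyl and the enolate towards C12'; silylation with Me3SiCl/Et3N gives 7.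

**Step 8.** The Grignard reagent may attack the ester, or the lactone once formed, instead of the epoxide. Magnesium salts may induce a 1,2-shift in an epoxide that sits beside a quaternary carbon.
Fallback, from 10 back to 14 (step 7 is skipped): prenyl chloride and activated barium (BaI2 reduced with lithium biphenylide, THF, −78 °C) give (3-methylbut-2-en-1-yl)barium chloride F7. This reagent adds to aldehydes through its α-carbon and should give hydroxy ester 13 directly from 10, which lactonises to 14 as in step 8.

**Step 14.** Proton transfer from the α-carbon of the lactone to the sulfonyl carbanion may compete with acylation at a carbonyl flanked by a neopentyl-type carbon. The step also consumes two equivalents of the sulfone.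
Fallback, from 14 back to 27: the lactone is opened with Me(MeO)NH·HCl/Me3Al (CH2Cl2, 0 °C) to 2-[(1R,2R)-2-(1-hydroxy-4-methylpent-3-en-1-yl)-1,2-dimethylcyclopentyl]-N-methoxy-N-methylacetamide F8. This is silylated at once (Et3SiOTf, 2,6-lutidine) to its triethylsilyl ether F9. Addition of 25 (1.2 equiv) to this amide, whose tetrahedral adduct persists until work-up so that one equivalent suffices, gives the silylated β-keto sulfone F10. SmI2/MeOH as in step 15 gives the silylated ketone F11, and HF·pyridine (THF/pyridine, 0 °C) removes the triethylsilyl group to give 27.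

**Step 15.** The dienolate may be protonated at C2', or the product may undergo a prototropic shift, either of which brings the C2'=C3' alkene into conjugation with C5'. The same shift threatens in steps 16 and 17, which is why both are buffered.
Fallback, from 14 and 22 back to 28 (steps 14–16 are replaced): both ketones are made by oxidation, so no enolate of C5' is generated. i-Bu2AlH (CH2Cl2, −78 °C) reduces 14 to the lactol (4aR,7aR)-4a,7a-dimethyl-1-(3-methylbut-2-en-1-yl)octahydrocyclopenta[c]pyran-3-ol F12. Alcohol 22 is converted (MsCl, LiCl, 2,4,6-collidine, DMF, 0 °C) into {3-[(2E)-4-chloro-3-methylbut-2-en-1-yl]-4-methoxy-5-methylphenoxy}tri(propan-2-yl)silane F13, and activated barium at −78 °C turns this into the allylbarium chloride F14. F14 (2.5 equiv) adds through its α-carbon, with retention of the E geometry, to the open hydroxy aldehyde form of F12 to give (4E)-1-[(1R,2R)-2-(1-hydroxy-4-methylpent-3-en-1-yl)-1,2-dimethylcyclopentyl]-6-{2-methoxy-3-methyl-5-[tri(propan-2-yl)silyloxy]phenyl}-4-methylhex-4-en-2-ol F15. Buffered Dess–Martin oxidation of both carbinols gives 28.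

## Further compounds

F1 | step 3 | racemic 5-methylbicyclo[3.3.0]oct-1-en-3-one | O=C1CC2(C)CCCC2=C1
F2 | step 3 | racemic cis-1,5-dimethyl-3-(trimethylsilyloxy)bicyclo[3.3.0]oct-2-ene (relative configuration shown) | C[Si](C)(C)OC1=C[C@]2(C)CCC[C@]2(C)C1
F3 | step 3 | cis-1,5-dimethylbicyclo[3.3.0]octan-3-one (meso) | O=C1C[C@@]2(C)CCC[C@@]2(C)C1
F4 | step 4 | (5R)-5-methylbicyclo[3.3.0]oct-1-en-3-ol (either C3 epimer) | OC1C[C@@]2(C)CCCC2=C1
F5 | step 4 | 6-methyltricyclo[4.3.0.0^1,3]nonan-4-ol, cyclopropane CH2 cis to the C6 methyl, configuration derived from (R)-6 | OC1C[C@@]2(C)CCC[C@]23C[C@H]13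
F6 | step 4 | 6-methyltricyclo[4.3.0.0^1,3]nonan-4-one, cyclopropane CH2 cis to the C6 methyl | O=C1C[C@@]2(C)CCC[C@]23C[C@H]13
F7 | step 8 | (3-methylbut-2-en-1-yl)barium chloride | CC(C)=CC[Ba]Cl
F8 | step 14 | 2-[(1R,2R)-2-(1-hydroxy-4-methylpent-3-en-1-yl)-1,2-dimethylcyclopentyl]-N-methoxy-N-methylacetamide | CON(C)C(=O)C[C@@]1(C)CCC[C@@]1(C)C(O)CC=C(C)C
F9 | step 14 | N-methoxy-N-methyl-2-[(1R,2R)-1,2-dimethyl-2-(4-methyl-1-triethylsilyloxypent-3-en-1-yl)cyclopentyl]acetamide | CON(C)C(=O)C[C@@]1(C)CCC[C@@]1(C)C(O[Si](CC)(CC)CC)CC=C(C)C
F10 | step 14 | triethylsilyl ether of 26 at the carbinol oxygen | COc1c(C)cc(O[Si](C(C)C)(C(C)C)C(C)C)cc1C/C=C(\C)C(S(=O)(=O)c2ccccc2)C(=O)C[C@@]1(C)CCC[C@@]1(C)C(O[Si](CC)(CC)CC)CC=C(C)C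
F11 | step 14 | triethylsilyl ether of 27 at the carbinol oxygen | COc1c(C)cc(O[Si](C(C)C)(C(C)C)C(C)C)cc1C/C=C(\C)CC(=O)C[C@@]1(C)CCC[C@@]1(C)C(O[Si](CC)(CC)CC)CC=C(C)C
F12 | step 15 | (4aR,7aR)-4a,7a-dimethyl-1-(3-methylbut-2-en-1-yl)octahydrocyclopenta[c]pyran-3-ol | OC1C[C@@]2(C)CCC[C@@]2(C)C(CC=C(C)C)O1
F13 | step 15 | {3-[(2E)-4-chloro-3-methylbut-2-en-1-yl]-4-methoxy-5-methylphenoxy}tri(propan-2-yl)silane | COc1c(C)cc(O[Si](C(C)C)(C(C)C)C(C)C)cc1C/C=C(\C)CCl
F14 | step 15 | [(2E)-4-{2-methoxy-3-methyl-5-[tri(propan-2-yl)silyloxy]phenyl}-2-methylbut-2-en-1-yl]barium chloride | COc1c(C)cc(O[Si](C(C)C)(C(C)C)C(C)C)cc1C/C=C(\C)C[Ba]Cl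
F15 | step 15 | (4E)-1-[(1R,2R)-2-(1-hydroxy-4-methylpent-3-en-1-yl)-1,2-dimethylcyclopentyl]-6-{2-methoxy-3-methyl-5-[tri(propan-2-yl)silyloxy]phenyl}-4-methylhex-4-en-2-ol | COc1c(C)cc(O[Si](C(C)C)(C(C)C)C(C)C)cc1C/C=C(\C)CC(O)C[C@@]1(C)CCC[C@@]1(C)C(O)CC=C(C)C
A1 | alternative 1 | cyclopentene-fused menthyloxybutenolide, 3-menthyloxy-3,4,5,6-tetrahydro-1H-cyclopenta[c]furan-1-one | O=C1O[C@@H](O[C@@H]3C[C@H](C)CC[C@H]3C(C)C)C2=C1CCC2
A2 | alternative 1 | cis-fused dimethyl lactone acetal | O=C1O[C@@H](O[C@@H]3C[C@H](C)CC[C@H]3C(C)C)[C@@]2(C)CCC[C@@]12C
A3 | alternative 2 | 2-tert-butyl-6-methyl-1,3-dioxin-4-one (one enantiomer; the SMILES of A3 and A5 omit the configuration of its acetal carbon) | O=C1OC(C(C)(C)C)OC(C)=C1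
A4 | alternative 2 | 1,2-dimethylcyclopentene | CC1=C(C)CCC1
A5 | alternative 2 | cis-anti-cis cyclobutane photoadduct | O=C1OC(C(C)(C)C)O[C@]2(C)[C@H]1[C@@]3(C)CCC[C@@]23C
A6 | alternative 3 | biacetyl (butane-2,3-dione) | CC(=O)C(C)=O
A7 | alternative 3 | dimethyl 3-oxoglutarate | COC(=O)CC(=O)CC(=O)OC
A8 | alternative 3 | cis-1,5-dimethylbicyclo[3.3.0]octane-3,7-dione (meso) | O=C1C[C@@]2(C)CC(=O)C[C@@]2(C)C1
A9 | alternative 3 | cis-1,5-dimethylbicyclo[3.3.0]octan-3-one (meso) | O=C1C[C@@]2(C)CCC[C@@]2(C)C1
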